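The flavanone is disconnected at C2–C3. C2 carries exactly the atoms of an O-benzyl group on O1 (O1, a phenyl ring, one hydrogen), and C3, alpha to the C4 ketone, is the carbon of a diazomethyl ketone. A chiral dirhodium carboxylate therefore turns an aryl diazomethyl ketone bearing that benzyl ether into ring C in one operation, forming C2–C3 by carbene insertion into a benzylic C–H bond and setting C2. The precursor is a pentasubstituted 2-(benzyloxy)aryl diazoketone with the pyranylmethyl group already at the future C8, benzyl ethers on O7 and the pyranone oxygen, and a benzyl carbonate on O5, so that one neutral hydrogenolysis finishes the synthesis.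

Key step: step 8

Assumption: the enantiomer of Rh2(PTTL)4 used is taken to be the one that delivers the 2S product (CIP order at C2: O1 > phenyl > C3 > H).

Design notes:
- O5 carries a benzyl carbonate. Like a hindered ester it makes that oxygen non-nucleophilic and offers no reachable activated C–H bond, but it leaves by hydrogenolysis. A pivalate would need basic cleavage, which endangers C2 through reversible ring opening to the chalcone.
- The diazoketone is made from an aroyl chloride and diazomethane, not by diazo transfer to a methyl ketone enolate. A strong base would meet both the ortho acyloxy group (acyl migration of the Baker–Venkataraman type) and the acidic 6-ethyl CH2 of the 4-alkoxypyranone. The aromatic building block is therefore 2,4,6-trihydroxybenzaldehyde.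

Step 1
Reactants: 1 pentan-3-one; 2 malonyl dichloride
Product: 3 6-ethyl-4-hydroxy-5-methyl-2H-pyran-2-one
Conditions: 1 (3 equiv), neat, 0 °C → rt, then 50 °C; trituration with Et2O
Reagents that add atoms: none
Why: Acylative cyclocondensation of an enolisable ketone with malonyl dichloride (C-acylation of the enol, then lactonisation through the enol oxygen) is a known entry to 4-hydroxy-2-pyranones, and the symmetrical ketone can give only the 6-ethyl-5-methyl isomer.

Step 2
Reactants: 3 6-ethyl-4-hydroxy-5-methyl-2H-pyran-2-one; 4 Eschenmoser's salt (CH2=NMe2+ I−); 5 2,4,6-trihydroxybenzaldehyde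
Product: 8 3-[(6-ethyl-4-hydroxy-5-methyl-2-oxo-2H-pyran-3-yl)methyl]-2,4,6-trihydroxybenzaldehyde, via pyranone Mannich base hydroiodide 6 (not isolated), via 3-methylidenepyrandione 7 (not isolated)
Conditions: 4 (1.0 equiv), MeCN, rt; then 5 (2.5 equiv), 70 °C
Reagents that add atoms: Eschenmoser's salt (N,N-dimethylmethyleneiminium iodide), C=[N+](C)C.[I-]
Why: Mannich reaction at C3, the only free nucleophilic carbon of 3, gives 6, which on heating loses dimethylamine to the pyranone methide 7 (an ortho-quinone-methide analogue) that is captured in a Friedel–Crafts-type conjugate addition by the phloroglucinol ring of 5, whose two free ring positions are equivalent; full conversion of 3 into 6 before 5 is added and an excess of 5 suppress bis(pyranonyl)methane formation and double alkylation.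

Step 3
Reactants: 8 3-[(6-ethyl-4-hydroxy-5-methyl-2-oxo-2H-pyran-3-yl)methyl]-2,4,6-trihydroxybenzaldehyde; 9 benzyl alcohol
Product: 10 4-(benzyloxy)-3-{[4-(benzyloxy)-6-ethyl-5-methyl-2-oxo-2H-pyran-3-yl]methyl}-2,6-dihydroxybenzaldehyde
Conditions: BnOH (2.05 equiv), PPh3, DIAD, THF, 0 °C → rt
Reagents that add atoms: benzyl alcohol, OCc1ccccc1
Why: The Mitsunobu reaction selects pronucleophiles by acidity, so the vinylogous-acid hydroxyl on C4 of the pyranone and the non-chelated hydroxyl para to the formyl group are etherified while the two hydroxyls hydrogen-bonded to the aldehyde are left, and the pyranone reacts at O4 without C-alkylation.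

Step 4
Reactants: 10 4-(benzyloxy)-3-{[4-(benzyloxy)-6-ethyl-5-methyl-2-oxo-2H-pyran-3-yl]methyl}-2,6-dihydroxybenzaldehyde; 11 benzyl chloroformate
Product: 12 benzyl 5-(benzyloxy)-4-{[4-(benzyloxy)-6-ethyl-5-methyl-2-oxo-2H-pyran-3-yl]methyl}-2-formyl-3-hydroxyphenyl carbonate
Conditions: CbzCl (1.05 equiv), i-Pr2NEt, CH2Cl2, −40 → 0 °C
Reagents that add atoms: benzyl chloroformate, O=C(Cl)OCc1ccccc1
Why: O-Acylation (carbonate formation) with one equivalent at low temperature should take the chelated phenol flanked by a ring hydrogen and not the one buttressed by the pyranylmethyl group, and the remaining hydroxyl, then the sole hydrogen-bond donor to the aldehyde, resists a second acylation.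

Step 5
Reactants: 12 benzyl 5-(benzyloxy)-4-{[4-(benzyloxy)-6-ethyl-5-methyl-2-oxo-2H-pyran-3-yl]methyl}-2-formyl-3-hydroxyphenyl carbonate; 9 benzyl alcohol
Product: 13 benzyl 3,5-bis(benzyloxy)-4-{[4-(benzyloxy)-6-ethyl-5-methyl-2-oxo-2H-pyran-3-yl]methyl}-2-formylphenyl carbonate
Conditions: BnOH (1.5 equiv), PPh3, DIAD, THF, 0 °C → rt
Reagents that add atoms: benzyl alcohol, OCc1ccccc1
Why: Mitsunobu O-benzylation proceeds under neutral conditions even on hindered, hydrogen-bonded phenols, so the aryl carbonate is not exposed to base; this benzyl group supplies C2, its hydrogen atoms and ring B.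

Step 6
Reactants: 13 benzyl 3,5-bis(benzyloxy)-4-{[4-(benzyloxy)-6-ethyl-5-methyl-2-oxo-2H-pyran-3-yl]methyl}-2-formylphenyl carbonate
Product: 14 2,4-bis(benzyloxy)-6-{[(benzyloxy)carbonyl]oxy}-3-{[4-(benzyloxy)-6-ethyl-5-methyl-2-oxo-2H-pyran-3-yl]methyl}benzoic acid
Conditions: NaClO2, NaH2PO4, 2-methyl-2-butene, t-BuOH/THF/H2O, 0 °C → rt
Reagents that add atoms: sodium chlorite, [Na+].[O-]Cl=O
Why: Pinnick oxidation with buffered chlorous acid converts the hindered aryl aldehyde into the acid without touching ethers, carbonate or pyranone, the alkene scavenging hypochlorous acid before it can chlorinate the electron-rich rings.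

Step 7
Reactants: 14 2,4-bis(benzyloxy)-6-{[(benzyloxy)carbonyl]oxy}-3-{[4-(benzyloxy)-6-ethyl-5-methyl-2-oxo-2H-pyran-3-yl]methyl}benzoic acid; 15 diazomethane
Product: 17 benzyl 3,5-bis(benzyloxy)-4-{[4-(benzyloxy)-6-ethyl-5-methyl-2-oxo-2H-pyran-3-yl]methyl}-2-(diazoacetyl)phenyl carbonate, via aroyl chloride 16 (not isolated)
Conditions: 1-chloro-N,N,2-trimethylprop-1-en-1-amine (1.3 equiv), CH2Cl2, 0 °C → rt; then CH2N2 (4 equiv), Et3N (1.2 equiv), Et2O, 0 °C → rt
Reagents that add atoms: diazomethane, C=[N+]=[N-]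
Why: The acid chloride is formed under neutral conditions with the α-chloroenamine and acylates diazomethane (the first stage of an Arndt–Eistert homologation, triethylamine taking up HCl), which gives the terminal diazoketone without any enolate that could attack the ortho carbonate or the acidic 6-ethyl group of the pyranone.

Step 8
Reactants: 17 benzyl 3,5-bis(benzyloxy)-4-{[4-(benzyloxy)-6-ethyl-5-methyl-2-oxo-2H-pyran-3-yl]methyl}-2-(diazoacetyl)phenyl carbonate
Product: 18 benzyl (2S)-7-(benzyloxy)-8-{[4-(benzyloxy)-6-ethyl-5-methyl-2-oxo-2H-pyran-3-yl]methyl}-4-oxo-2-phenyl-3,4-dihydro-2H-chromen-5-yl carbonate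
Conditions: dirhodium tetrakis(N-phthaloyl-tert-leucinate), Rh2(PTTL)4 (2 mol %), toluene, 4 Å MS, −20 → 0 °C, slow addition of 17
Reagents that add atoms: none
Why: Rh2(PTTL)4 extrudes N2 from 17 to give an electrophilic dirhodium carbene at the future C3, which inserts through a concerted, asynchronous, hydride-transfer-like three-centre transition state into a benzylic C–H bond of the ether on O1 and so forms C2–C3. The closest known reaction type is the dirhodium-carboxylate-catalysed intramolecular C–H insertion of ortho-alkoxyaryl diazoketones to 2-substituted chroman-4-ones. Ring C closes as a six-membered ring by 1,6-insertion, because the atom at the normally favoured 1,5-position is O1 and carries no hydrogen. The stereocentre C2 is set by the chiral phthalimido-carboxylate ligand sphere, which differentiates the two enantiotopic benzylic hydrogens (catalyst enantiomer chosen for 2S). The step needs chemoselectivity for insertion over oxonium-ylide formation at O1 with [1,2]-benzyl shift to a 2-benzylbenzofuran-3-one, and site selectivity among four benzylic CH2 groups; the first is helped by the weakly basic, doubly flanked aryl ether oxygen and a carboxylate catalyst, the second by geometry, since only the O1 benzyl group reaches the carbene through a six-membered transition state, the other three would need eight-membered or larger ones, and the carbonate oxygen on O5 neither forms an ylide nor activates a C–H bond.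

Step 9
Reactants: 18 benzyl (2S)-7-(benzyloxy)-8-{[4-(benzyloxy)-6-ethyl-5-methyl-2-oxo-2H-pyran-3-yl]methyl}-4-oxo-2-phenyl-3,4-dihydro-2H-chromen-5-yl carbonate
Product: 19 (2S)-8-[(6-ethyl-4-hydroxy-5-methyl-2-oxo-2H-pyran-3-yl)methyl]-5,7-dihydroxy-2-phenyl-2,3-dihydro-4H-chromen-4-one (CNP0326321.1)
Conditions: H2 (1 atm), 10% Pd/C, EtOAc/MeOH, rt; filtered when uptake stops
Reagents that add atoms: none
Why: Hydrogenolysis cleaves the two benzyl ethers and the benzyl carbonate (which then loses CO2) under neutral conditions, so the C2 stereocentre, which would racemise through retro-oxa-Michael opening to the chalcone, is never exposed to base; the reaction is stopped at the end of hydrogen uptake to spare the O1–C2 bond.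

Compound list
1 | pentan-3-one | CCC(=O)CC | starting material
2 | malonyl dichloride | O=C(Cl)CC(=O)Cl | starting material
3 | 6-ethyl-4-hydroxy-5-methyl-2H-pyran-2-one | CCc1oc(=O)cc(O)c1C | intermediate
4 | Eschenmoser's salt (N,N-dimethylmethyleneiminium iodide) | C=[N+](C)C.[I-] | starting material
5 | 2,4,6-trihydroxybenzaldehyde | O=Cc1c(O)cc(O)cc1O | starting material
6 | 3-[(dimethylamino)methyl]-6-ethyl-4-hydroxy-5-methyl-2H-pyran-2-one hydroiodide | CCc1oc(=O)c(C[NH+](C)C)c(O)c1C.[I-] | intermediate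
7 | 6-ethyl-5-methyl-3-methylidene-2H-pyran-2,4(3H)-dione | CCC1=C(C)C(=O)C(=C)C(=O)O1 | intermediate
8 | 3-[(6-ethyl-4-hydroxy-5-methyl-2-oxo-2H-pyran-3-yl)methyl]-2,4,6-trihydroxybenzaldehyde | CCc1oc(=O)c(Cc2c(O)cc(O)c(C=O)c2O)c(O)c1C | intermediate
9 | benzyl alcohol | OCc1ccccc1 | starting material
10 | 4-(benzyloxy)-3-{[4-(benzyloxy)-6-ethyl-5-methyl-2-oxo-2H-pyran-3-yl]methyl}-2,6-dihydroxybenzaldehyde | CCc1oc(=O)c(Cc2c(OCc3ccccc3)cc(O)c(C=O)c2O)c(OCc2ccccc2)c1C | intermediate
11 | benzyl chloroformate | O=C(Cl)OCc1ccccc1 | starting material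
12 | benzyl 5-(benzyloxy)-4-{[4-(benzyloxy)-6-ethyl-5-methyl-2-oxo-2H-pyran-3-yl]methyl}-2-formyl-3-hydroxyphenyl carbonate | CCc1oc(=O)c(Cc2c(OCc3ccccc3)cc(OC(=O)OCc3ccccc3)c(C=O)c2O)c(OCc2ccccc2)c1C | intermediate
13 | benzyl 3,5-bis(benzyloxy)-4-{[4-(benzyloxy)-6-ethyl-5-methyl-2-oxo-2H-pyran-3-yl]methyl}-2-formylphenyl carbonate | CCc1oc(=O)c(Cc2c(OCc3ccccc3)cc(OC(=O)OCc3ccccc3)c(C=O)c2OCc2ccccc2)c(OCc2ccccc2)c1C | intermediate
14 | 2,4-bis(benzyloxy)-6-{[(benzyloxy)carbonyl]oxy}-3-{[4-(benzyloxy)-6-ethyl-5-methyl-2-oxo-2H-pyran-3-yl]methyl}benzoic acid | CCc1oc(=O)c(Cc2c(OCc3ccccc3)cc(OC(=O)OCc3ccccc3)c(C(=O)O)c2OCc2ccccc2)c(OCc2ccccc2)c1C | intermediate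
15 | diazomethane (freshly generated from commercial N-methyl-N-nitroso-p-toluenesulfonamide) | C=[N+]=[N-] | starting material
16 | 2,4-bis(benzyloxy)-6-{[(benzyloxy)carbonyl]oxy}-3-{[4-(benzyloxy)-6-ethyl-5-methyl-2-oxo-2H-pyran-3-yl]methyl}benzoyl chloride | CCc1oc(=O)c(Cc2c(OCc3ccccc3)cc(OC(=O)OCc3ccccc3)c(C(=O)Cl)c2OCc2ccccc2)c(OCc2ccccc2)c1C | intermediate
17 | benzyl 3,5-bis(benzyloxy)-4-{[4-(benzyloxy)-6-ethyl-5-methyl-2-oxo-2H-pyran-3-yl]methyl}-2-(diazoacetyl)phenyl carbonate | [N-]=[N+]=CC(=O)c1c(OC(=O)OCc2ccccc2)cc(OCc2ccccc2)c(Cc2c(OCc3ccccc3)c(C)c(CC)oc2=O)c1OCc1ccccc1 | intermediate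
18 | benzyl (2S)-7-(benzyloxy)-8-{[4-(benzyloxy)-6-ethyl-5-methyl-2-oxo-2H-pyran-3-yl]methyl}-4-oxo-2-phenyl-3,4-dihydro-2H-chromen-5-yl carbonate | CCc1oc(=O)c(Cc2c(OCc4ccccc4)cc(OC(=O)OCc4ccccc4)c3c2O[C@H](c2ccccc2)CC3=O)c(OCc2ccccc2)c1C | intermediate
19 | (2S)-8-[(6-ethyl-4-hydroxy-5-methyl-2-oxo-2H-pyran-3-yl)methyl]-5,7-dihydroxy-2-phenyl-2,3-dihydro-4H-chromen-4-one | CCc1oc(=O)c(Cc2c(O)cc(O)c3c2O[C@H](c2ccccc2)CC3=O)c(O)c1C | target

Total step count: 9. Longest linear sequence: 9 steps (steps 1 to 9 from pentan-3-one; the aldehyde 5 enters at step 2 without steps of its own).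

Steps most likely to fail

Step 8. The carbene may be diverted to an oxonium ylide at O1 followed by benzyl shift, or the catalyst may discriminate poorly between the two enantiotopic benzylic hydrogens. The fallback gives up the carbene and introduces ring B by asymmetric conjugate arylation of a chromone. It sets out from 10. Benzylation of its less hindered chelated hydroxyl (BnBr, K2CO3, DMF, rt) should give the 2-hydroxy-4,6-bis(benzyloxy) aldehyde F1, in which the only free hydroxyl is the hindered one that becomes O1. Addition of HC≡CMgBr (THF, −78 → 0 °C) gives the racemic propargylic alcohol F2, and MnO2 in CH2Cl2 oxidises it to the ortho-hydroxyaryl ynone F3. Diethylamine in ethanol closes F3 through the enaminone to the 5,7-bis(benzyloxy)chromone F4. Phenylboronic acid with Pd(OCOCF3)2, a chiral tert-butyl pyridine-oxazoline ligand (enantiomer chosen for 2S), NH4PF6 and water in 1,2-dichloroethane at 60 °C then adds phenyl to C2 and gives the (2S)-tribenzyl flavanone F5. Hydrogenolysis under the conditions of step 9 comes back to the route at 19.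

Step 2. The pyranone methide may be consumed by a second pyranone, or the product may be alkylated twice, so that the mixed methylene-bridged compound is formed inefficiently. The fallback reverses the roles of the partners. It sets out from 5, which is aminomethylated with one equivalent of CH2=NMe2+ I− (MeCN, rt, then NaHCO3) to 3-[(dimethylamino)methyl]-2,4,6-trihydroxybenzaldehyde F6. Heating F6 with an excess of the strongly C-nucleophilic pyranone 3 in dioxane at 100 °C expels dimethylamine; the aryl ortho-quinone methide so formed is trapped at C3 of 3, and the sequence returns to the route at 8.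

Step 4. Acylation may not distinguish cleanly between the two formyl-chelated hydroxyls, or may go on to the bis-carbonate. The fallback is a silyl relay that places the carbonate last, on the only hydroxyl then free. It sets out from 10. The bulkier i-Pr3SiCl (imidazole, DMF) should silylate only the unhindered chelated hydroxyl and give the silyl ether F7. Mitsunobu benzylation of the remaining hindered hydroxyl (BnOH, PPh3, DIAD) gives the silyl benzyl ether F8, and Bu4NF buffered with AcOH in THF releases the phenol F9. CbzCl with i-Pr2NEt in CH2Cl2 then returns to the route at 13.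

Further compounds
F1 | step 8 | 4,6-bis(benzyloxy)-3-{[4-(benzyloxy)-6-ethyl-5-methyl-2-oxo-2H-pyran-3-yl]methyl}-2-hydroxybenzaldehyde | CCc1oc(=O)c(Cc2c(OCc3ccccc3)cc(OCc3ccccc3)c(C=O)c2O)c(OCc2ccccc2)c1C
F2 | step 8 | 4-(benzyloxy)-3-{[4,6-bis(benzyloxy)-2-hydroxy-3-(1-hydroxyprop-2-yn-1-yl)phenyl]methyl}-6-ethyl-5-methyl-2H-pyran-2-one (racemic) | CCc1oc(=O)c(Cc2c(OCc3ccccc3)cc(OCc3ccccc3)c(C(O)C#C)c2O)c(OCc2ccccc2)c1C
F3 | step 8 | 1-[4,6-bis(benzyloxy)-3-{[4-(benzyloxy)-6-ethyl-5-methyl-2-oxo-2H-pyran-3-yl]methyl}-2-hydroxyphenyl]prop-2-yn-1-one | CCc1oc(=O)c(Cc2c(OCc3ccccc3)cc(OCc3ccccc3)c(C(=O)C#C)c2O)c(OCc2ccccc2)c1C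
F4 | step 8 | 5,7-bis(benzyloxy)-8-{[4-(benzyloxy)-6-ethyl-5-methyl-2-oxo-2H-pyran-3-yl]methyl}-4H-chromen-4-one | CCc1oc(=O)c(Cc2c(OCc4ccccc4)cc(OCc4ccccc4)c3c2occc3=O)c(OCc2ccccc2)c1C
F5 | step 8 | (2S)-5,7-bis(benzyloxy)-8-{[4-(benzyloxy)-6-ethyl-5-methyl-2-oxo-2H-pyran-3-yl]methyl}-2-phenyl-2,3-dihydro-4H-chromen-4-one | CCc1oc(=O)c(Cc2c(OCc4ccccc4)cc(OCc4ccccc4)c3c2O[C@H](c2ccccc2)CC3=O)c(OCc2ccccc2)c1C
F6 | step 2 | 3-[(dimethylamino)methyl]-2,4,6-trihydroxybenzaldehyde | CN(C)Cc1c(O)cc(O)c(C=O)c1O
F7 | step 4 | 4-(benzyloxy)-3-{[4-(benzyloxy)-6-ethyl-5-methyl-2-oxo-2H-pyran-3-yl]methyl}-2-hydroxy-6-[(triisopropylsilyl)oxy]benzaldehyde | CCc1oc(=O)c(Cc2c(OCc3ccccc3)cc(O[Si](C(C)C)(C(C)C)C(C)C)c(C=O)c2O)c(OCc2ccccc2)c1C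
F8 | step 4 | 2,4-bis(benzyloxy)-3-{[4-(benzyloxy)-6-ethyl-5-methyl-2-oxo-2H-pyran-3-yl]methyl}-6-[(triisopropylsilyl)oxy]benzaldehyde | CCc1oc(=O)c(Cc2c(OCc3ccccc3)cc(O[Si](C(C)C)(C(C)C)C(C)C)c(C=O)c2OCc2ccccc2)c(OCc2ccccc2)c1C
F9 | step 4 | 2,4-bis(benzyloxy)-3-{[4-(benzyloxy)-6-ethyl-5-methyl-2-oxo-2H-pyran-3-yl]methyl}-6-hydroxybenzaldehyde | CCc1oc(=O)c(Cc2c(OCc3ccccc3)cc(O)c(C=O)c2OCc2ccccc2)c(OCc2ccccc2)c1C
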